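The route rests on cutting the C2–C3 bond of the flavanone ring C. Its precursor is an open aryl benzyl ether: ring A carries an α-diazoketone (future C4 and C3) and, ortho to it, the O1–CH2 group whose carbon (future C2) is benzylic to the catechol ring B, which already bears the perbenzylated luteolin at C2'. A chiral dirhodium carboxylate converts the diazo carbon into a carbenoid that inserts into one enantiotopic C2–H bond, a bond activated by O1 and by the electron-rich ring B. One operation thus closes ring C and sets (2S). Suzuki coupling, Mitsunobu etherification and diazo transfer assemble the precursor; desilylation and hydrogenolysis finish.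

Key step: step 11

Assumption: the target string fixes only C2 (S); the 2'–8'' biaryl axis is left undefined, so any rotamer mixture about that axis counts as the target.

Rings A, B and C and unprimed or single-primed locants refer to the flavanone half; double- and triple-primed locants refer to the luteolin unit. Bn = benzyl, TIPS = triisopropylsilyl.

Step 1
Reactants: 1 luteolin
Product: 2 5,7,3',4'-tetra-O-benzylluteolin
Conditions: BnBr (excess), K2CO3, DMF, 80 °C
Reagents that add atoms: benzyl bromide, BrCc1ccccc1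
Why: Williamson O-alkylation of all four phenols, the hydrogen-bonded 5-OH being forced by excess halide and heat.

Step 2
Reactants: 2 5,7,3',4'-tetra-O-benzylluteolin
Product: 3 8-iodo-5,7,3',4'-tetra-O-benzylluteolin
Conditions: NIS, CF3CO2H (cat.), CH2Cl2–MeCN, 0 °C to rt
Reagents that add atoms: N-iodosuccinimide, O=C1CCC(=O)N1I
Why: Electrophilic aromatic iodination should go to C8, the most nucleophilic carbon of a 5,7-dialkoxychromone (ortho to O1 and 7-OBn, para to 5-OBn) once the 5-OH is capped.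

Step 3
Reactants: 3 8-iodo-5,7,3',4'-tetra-O-benzylluteolin
Product: 4 8-(pinacolatoboryl)-5,7,3',4'-tetra-O-benzylluteolin
Conditions: B2pin2, PdCl2(dppf), KOAc, dioxane, 90 °C
Reagents that add atoms: bis(pinacolato)diboron, CC1(C)OB(OC1(C)C)B1OC(C)(C)C(C)(C)O1
Why: Miyaura borylation of an aryl iodide, with KOAc as a base too weak to start a homo-coupling.

Step 4
Reactants: 5 2-bromo-3-hydroxy-4-methoxybenzaldehyde
Product: 6 2-bromo-3,4-dihydroxybenzaldehyde
Conditions: BBr3, CH2Cl2, −78 °C to rt; then H2O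
Reagents that add atoms: none
Why: Lewis-acid cleavage of the aryl methyl ether by BBr3 (bromide attack on the O-methyl of the borane adduct) frees the catechol.

Step 5
Reactants: 6 2-bromo-3,4-dihydroxybenzaldehyde
Product: 7 3,4-bis(benzyloxy)-2-bromobenzaldehyde
Conditions: BnBr, K2CO3, DMF, 50 °C
Reagents that add atoms: benzyl bromide, BrCc1ccccc1
Why: Williamson O-alkylation of both catechol hydroxyls.

Step 6
Reactants: 4 8-(pinacolatoboryl)-5,7,3',4'-tetra-O-benzylluteolin; 7 3,4-bis(benzyloxy)-2-bromobenzaldehyde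
Product: 8 3,4-bis(benzyloxy)-2-(5,7,3',4'-tetra-O-benzylluteolin-8-yl)benzaldehyde
Conditions: Pd(OAc)2, SPhos, K3PO4, toluene–H2O, 100 °C
Reagents that add atoms: none
Why: Suzuki–Miyaura coupling, in which the ortho-formyl bromide adds readily to zerovalent palladium and the bulky biarylphosphine SPhos permits a tetra-ortho-substituted biaryl.

Step 7
Reactants: 8 3,4-bis(benzyloxy)-2-(5,7,3',4'-tetra-O-benzylluteolin-8-yl)benzaldehyde
Product: 9 [3,4-bis(benzyloxy)-2-(5,7,3',4'-tetra-O-benzylluteolin-8-yl)phenyl]methanol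
Conditions: NaBH4, THF–MeOH, 0 °C
Reagents that add atoms: none
Why: Hydride reduction of the aldehyde by NaBH4 is much faster than attack on the vinylogous-ester carbonyl of the chromone.

Step 8
Reactants: 10 2,4,6-trihydroxyacetophenone (dried)
Product: 11 2-hydroxy-4,6-bis(triisopropylsilyloxy)acetophenone
Conditions: TIPSCl (2.1 equiv), imidazole, DMF, 0 °C to rt
Reagents that add atoms: triisopropylsilyl chloride, CC(C)[Si](Cl)(C(C)C)C(C)C
Why: Silylation takes the free 4-OH and one of the two equivalent ortho hydroxyls, while the last OH, hydrogen bonded to the acetyl group and now hindered, should resist the bulky chloride.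

Step 9
Reactants: 9 [3,4-bis(benzyloxy)-2-(5,7,3',4'-tetra-O-benzylluteolin-8-yl)phenyl]methanol; 11 2-hydroxy-4,6-bis(triisopropylsilyloxy)acetophenone
Product: 12 2-{[3,4-bis(benzyloxy)-2-(5,7,3',4'-tetra-O-benzylluteolin-8-yl)benzyl]oxy}-4,6-bis(triisopropylsilyloxy)acetophenone
Conditions: PPh3, DIAD, THF, 0 °C to rt
Reagents that add atoms: none
Why: Mitsunobu etherification of an acidic phenol with a primary benzylic alcohol runs under neutral conditions that spare the aryl silyl ethers.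

Step 10
Reactants: 12 2-{[3,4-bis(benzyloxy)-2-(5,7,3',4'-tetra-O-benzylluteolin-8-yl)benzyl]oxy}-4,6-bis(triisopropylsilyloxy)acetophenone
Product: 14 the α-diazoketone of 12 (2-diazo-1-arylethanone), via trifluoroacetyl diketone 13 (not isolated)
Conditions: LiN(SiMe3)2, THF, −78 °C; CF3CO2CH2CF3; aq. HCl work-up; then MsN3, Et3N, H2O, MeCN, rt
Reagents that add atoms: methanesulfonyl azide, CS(=O)(=O)N=[N+]=[N-] (the two diazo nitrogens); 2,2,2-trifluoroethyl trifluoroacetate, O=C(OCC(F)(F)F)C(F)(F)F (its CF3CO group is carried only by 13)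
Why: Detrifluoroacetylative diazo transfer (Danheiser variant of the Regitz reaction): Claisen-type trifluoroacetylation of the lithium enolate activates the methyl ketone, and the sulfonyl azide then delivers N2 with loss of the trifluoroacetyl group.

Step 11
Reactants: 14 the α-diazoketone of 12
Product: 15 (2S)-3',4',5'',7'',3''',4'''-hexa-O-benzyl-5,7-bis-O-(triisopropylsilyl) derivative of the target
Conditions: Rh2(BSP)4 (dirhodium tetrakis[N-(benzenesulfonyl)prolinate], 2 mol %), CH2Cl2, slow addition of 14, 0 °C to rt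
Reagents that add atoms: none
Why: The dirhodium carboxylate expels N2 from 14 to give an electrophilic α-keto rhodium carbenoid at C3, which inserts into one of the two enantiotopic C2–H bonds of the ArO–CH2–Ar unit through a three-centre, hydride-transfer-like transition state. The closest known reaction type is the dirhodium-carboxylate-catalysed intramolecular C–H insertion of o-alkoxyaryl diazoketones to chroman-4-ones, including its enantioselective form with chiral prolinate catalysts. Ring C is closed as a six-membered ring by 1,6-insertion; no five-membered alternative exists because the fifth chain atom is the ether oxygen O1. The C2 stereocentre is set by the chiral carboxylate ligands, which discriminate the two benzylic hydrogens; the catalyst antipode that delivers (2S) is to be fixed by a test run. The step needs site selectivity for the C2–H bond over ylide formation at O1 and over reaction at the second ortho substituent of ring A. The C2–H bond is activated by O1 and by the para-benzyloxy group of ring B, O1 is a weakly nucleophilic aryl ether oxygen, and the other ortho oxygen carries TIPS, which offers no α-C–H bond and shields that oxygen.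

Step 12
Reactants: 15 (2S)-hexa-O-benzyl-5,7-bis-O-TIPS flavanone
Product: 16 (2S)-3',4',5'',7'',3''',4'''-hexa-O-benzyl derivative of the target (5,7-OH free)
Conditions: Bu4NF, AcOH, THF, 0 °C
Reagents that add atoms: none
Why: Fluoride cleavage of the aryl silyl ethers, buffered with acetic acid so that no base-induced ring opening (retro-oxa-Michael) can scramble C2.

Step 13
Reactants: 16 (2S)-hexa-O-benzyl flavanone
Product: 17 target, (2S)-eriodictyol-(2'→8'')-luteolin
Conditions: H2 (1 atm), Pd/C, THF–MeOH, rt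
Reagents that add atoms: none
Why: Hydrogenolysis of the six benzyl ethers under neutral conditions leaves the C2 stereocentre, the flavanone ketone and the flavone double bond untouched when stopped at full debenzylation.

Compound list
1 | luteolin, 2-(3,4-dihydroxyphenyl)-5,7-dihydroxy-4H-chromen-4-one | O=c1cc(-c2ccc(O)c(O)c2)oc2cc(O)cc(O)c12 | starting material
2 | 5,7-bis(benzyloxy)-2-[3,4-bis(benzyloxy)phenyl]-4H-chromen-4-one | O=c1cc(-c2ccc(OCc3ccccc3)c(OCc3ccccc3)c2)oc2cc(OCc3ccccc3)cc(OCc3ccccc3)c12 | intermediate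
3 | 5,7-bis(benzyloxy)-2-[3,4-bis(benzyloxy)phenyl]-8-iodo-4H-chromen-4-one | O=c1cc(-c2ccc(OCc3ccccc3)c(OCc3ccccc3)c2)oc2c(I)c(OCc3ccccc3)cc(OCc3ccccc3)c12 | intermediate
4 | 5,7-bis(benzyloxy)-2-[3,4-bis(benzyloxy)phenyl]-8-(4,4,5,5-tetramethyl-1,3,2-dioxaborolan-2-yl)-4H-chromen-4-one | O=c1cc(-c2ccc(OCc3ccccc3)c(OCc3ccccc3)c2)oc2c(B3OC(C)(C)C(C)(C)O3)c(OCc3ccccc3)cc(OCc3ccccc3)c12 | intermediate
5 | 2-bromo-3-hydroxy-4-methoxybenzaldehyde | O=Cc1ccc(OC)c(O)c1Br | starting material
6 | 2-bromo-3,4-dihydroxybenzaldehyde | O=Cc1ccc(O)c(O)c1Br | intermediate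
7 | 3,4-bis(benzyloxy)-2-bromobenzaldehyde | O=Cc1ccc(OCc2ccccc2)c(OCc2ccccc2)c1Br | intermediate
8 | 3,4-bis(benzyloxy)-2-{5,7-bis(benzyloxy)-2-[3,4-bis(benzyloxy)phenyl]-4-oxo-4H-chromen-8-yl}benzaldehyde | O=Cc1ccc(OCc2ccccc2)c(OCc2ccccc2)c1-c1c(OCc2ccccc2)cc(OCc2ccccc2)c2c(=O)cc(-c3ccc(OCc4ccccc4)c(OCc4ccccc4)c3)oc12 | intermediate
9 | benzylic alcohol from 8, 8-[2,3-bis(benzyloxy)-6-(hydroxymethyl)phenyl]-5,7-bis(benzyloxy)-2-[3,4-bis(benzyloxy)phenyl]-4H-chromen-4-one | OCc1ccc(OCc2ccccc2)c(OCc2ccccc2)c1-c1c(OCc2ccccc2)cc(OCc2ccccc2)c2c(=O)cc(-c3ccc(OCc4ccccc4)c(OCc4ccccc4)c3)oc12 | intermediate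
10 | 2,4,6-trihydroxyacetophenone | CC(=O)c1c(O)cc(O)cc1O | starting material
11 | 1-[2-hydroxy-4,6-bis(triisopropylsilyloxy)phenyl]ethanone | CC(=O)c1c(O)cc(O[Si](C(C)C)(C(C)C)C(C)C)cc1O[Si](C(C)C)(C(C)C)C(C)C | intermediate
12 | aryl benzyl ether of 9 and 11 (ring A acetophenone, O1–CH2–ring B, luteolin unit at C2') | CC(=O)c1c(OCc2ccc(OCc3ccccc3)c(OCc3ccccc3)c2-c2c(OCc3ccccc3)cc(OCc3ccccc3)c3c(=O)cc(-c4ccc(OCc5ccccc5)c(OCc5ccccc5)c4)oc23)cc(O[Si](C(C)C)(C(C)C)C(C)C)cc1O[Si](C(C)C)(C(C)C)C(C)C | intermediate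
13 | 4,4,4-trifluoro-1-aryl-butane-1,3-dione from 12 (aryl as in 12) | O=C(CC(=O)C(F)(F)F)c1c(OCc2ccc(OCc3ccccc3)c(OCc3ccccc3)c2-c2c(OCc3ccccc3)cc(OCc3ccccc3)c3c(=O)cc(-c4ccc(OCc5ccccc5)c(OCc5ccccc5)c4)oc23)cc(O[Si](C(C)C)(C(C)C)C(C)C)cc1O[Si](C(C)C)(C(C)C)C(C)C | intermediate (not isolated)
14 | 2-diazo-1-aryl-ethanone from 12 (aryl as in 12) | [N-]=[N+]=CC(=O)c1c(OCc2ccc(OCc3ccccc3)c(OCc3ccccc3)c2-c2c(OCc3ccccc3)cc(OCc3ccccc3)c3c(=O)cc(-c4ccc(OCc5ccccc5)c(OCc5ccccc5)c4)oc23)cc(O[Si](C(C)C)(C(C)C)C(C)C)cc1O[Si](C(C)C)(C(C)C)C(C)C | intermediate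
15 | (2S)-flavanone, 5,7-bis-O-TIPS, 3',4',5'',7'',3''',4'''-hexa-O-benzyl | O=C1C[C@@H](c2ccc(OCc3ccccc3)c(OCc3ccccc3)c2-c2c(OCc3ccccc3)cc(OCc3ccccc3)c3c(=O)cc(-c4ccc(OCc5ccccc5)c(OCc5ccccc5)c4)oc23)Oc2cc(O[Si](C(C)C)(C(C)C)C(C)C)cc(O[Si](C(C)C)(C(C)C)C(C)C)c21 | intermediate
16 | (2S)-flavanone, 5,7-dihydroxy, 3',4',5'',7'',3''',4'''-hexa-O-benzyl | O=C1C[C@@H](c2ccc(OCc3ccccc3)c(OCc3ccccc3)c2-c2c(OCc3ccccc3)cc(OCc3ccccc3)c3c(=O)cc(-c4ccc(OCc5ccccc5)c(OCc5ccccc5)c4)oc23)Oc2cc(O)cc(O)c21 | intermediate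
17 | (2S)-eriodictyol-(2'→8'')-luteolin | O=C1C[C@@H](c2ccc(O)c(O)c2-c2c(O)cc(O)c3c(=O)cc(-c4ccc(O)c(O)c4)oc23)Oc2cc(O)cc(O)c21 | target

Total step count: 13. Longest linear sequence: 10 steps (steps 1, 2, 3, 6, 7, 9, 10, 11, 12, 13).

Steps most likely to fail

Step 11. The carbenoid may be captured by the lone pair of O1 (oxonium ylide, then 1,2-benzyl shift to a coumaranone), or the two benzylic hydrogens at the crowded methylene may be poorly discriminated. The fallback sets out from 12 and forms the same bond by an oxidative oxocarbenium cyclization. O-Acetylation of the lithium enolate of 12 (LiN(SiMe3)2, then Ac2O, THF, −78 °C) should give enol acetate F1. DDQ with 2,6-dichloropyridine and LiClO4 in 1,2-dichloroethane should abstract hydride from the electron-rich 3,4-dialkoxybenzylic ether carbon, and the resulting aryloxycarbenium ion is trapped by the enol acetate carbon with loss of the acetyl group to give racemic flavanone F2. Preparative chromatography on a chiral stationary phase sets aside the (2R)-enantiomer F3 and returns to the route at 15.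

Step 6. Protodeboronation of the hindered, electron-rich 8-boronate may outrun transmetalation in the tetra-ortho-substituted coupling. The fallback sets out from 7 and replaces the boronate by an organozinc partner. Acetalisation with ethylene glycol (p-TsOH, toluene, reflux) gives dioxolane F4. Bromine–lithium exchange (n-BuLi, THF, −78 °C) gives aryllithium F5, which is transmetalated with ZnCl2 to arylzinc chloride F6. Negishi coupling with iodide 3 (Pd2(dba)3, SPhos, THF, 60 °C) should give biaryl acetal F7, and aqueous HCl in THF returns to the route at 8 without passing through 4.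

Step 9. Displacement at the crowded benzylic alkoxyphosphonium ion by a hydrogen-bonded, hindered phenoxide may be slow, so that alkylation of the hydrazide takes over. The fallback sets out from 9 and separates activation from substitution. Appel bromination (CBr4, PPh3, CH2Cl2, 0 °C) gives benzylic bromide F8, and Williamson alkylation of phenol 11 with F8 (K2CO3, acetone, 50 °C) returns to the route at 12.

Further compounds
F1 | step 11 | enol acetate of 12, 1-aryl-vinyl acetate (aryl as in 12) | C=C(OC(C)=O)c1c(OCc2ccc(OCc3ccccc3)c(OCc3ccccc3)c2-c2c(OCc3ccccc3)cc(OCc3ccccc3)c3c(=O)cc(-c4ccc(OCc5ccccc5)c(OCc5ccccc5)c4)oc23)cc(O[Si](C(C)C)(C(C)C)C(C)C)cc1O[Si](C(C)C)(C(C)C)C(C)C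
F2 | step 11 | racemic form of 15 | O=C1CC(c2ccc(OCc3ccccc3)c(OCc3ccccc3)c2-c2c(OCc3ccccc3)cc(OCc3ccccc3)c3c(=O)cc(-c4ccc(OCc5ccccc5)c(OCc5ccccc5)c4)oc23)Oc2cc(O[Si](C(C)C)(C(C)C)C(C)C)cc(O[Si](C(C)C)(C(C)C)C(C)C)c21
F3 | step 11 | (2R)-enantiomer of 15 | O=C1C[C@H](c2ccc(OCc3ccccc3)c(OCc3ccccc3)c2-c2c(OCc3ccccc3)cc(OCc3ccccc3)c3c(=O)cc(-c4ccc(OCc5ccccc5)c(OCc5ccccc5)c4)oc23)Oc2cc(O[Si](C(C)C)(C(C)C)C(C)C)cc(O[Si](C(C)C)(C(C)C)C(C)C)c21
F4 | step 6 | 2-[3,4-bis(benzyloxy)-2-bromophenyl]-1,3-dioxolane | Brc1c(C2OCCO2)ccc(OCc2ccccc2)c1OCc1ccccc1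
F5 | step 6 | [2,3-bis(benzyloxy)-6-(1,3-dioxolan-2-yl)phenyl]lithium | [Li]c1c(C2OCCO2)ccc(OCc2ccccc2)c1OCc1ccccc1
F6 | step 6 | [2,3-bis(benzyloxy)-6-(1,3-dioxolan-2-yl)phenyl]zinc chloride | Cl[Zn]c1c(C2OCCO2)ccc(OCc2ccccc2)c1OCc1ccccc1
F7 | step 6 | ethylene acetal of 8 | C1COC(O1)c1ccc(OCc2ccccc2)c(OCc2ccccc2)c1-c1c(OCc2ccccc2)cc(OCc2ccccc2)c2c(=O)cc(-c3ccc(OCc4ccccc4)c(OCc4ccccc4)c3)oc12
F8 | step 9 | benzylic bromide from 9 | BrCc1ccc(OCc2ccccc2)c(OCc2ccccc2)c1-c1c(OCc2ccccc2)cc(OCc2ccccc2)c2c(=O)cc(-c3ccc(OCc4ccccc4)c(OCc4ccccc4)c3)oc12
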